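The cyclohexane ring C1–C6 (numbering below) is disconnected at C5–C6 and C1–C2 into a C2=C3–C4=C5 diene and a C1=C6 vinyl ketone (C7 as carbonyl, methylenated later). The plan exploits the 1,5-related oxygens on C3 and C8 (O–C3–C2–C1–C7–C8–O). A diisopropylsilylene unit ties the C3 dienol oxygen to the (8S)-carbinol. One thermal type 2 intramolecular Diels–Alder reaction of this silaketal triene forms both bonds and closes the carbocycle plus a temporary eight-membered dioxasila ring. It also enforces the 1,3 regiochemistry and sets C1 and C2 from C8. The resulting bridgehead silyl enol ether is the handle for the C3 hydroxyl and the C4–C5 epoxide.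

Key step: step 6

Numbering used throughout:
- Ring: C1 (bears the side chain), C2 (angelate), C3 (hydroxyl), C4 (methyl, epoxide), C5 (epoxide CH), C6 (CH2).
- Side chain: C7(=C14H2), C8 (angelate), C9 (CH2), C10–C11 (epoxide, C11 with two methyl groups).
- Target: (1S,2R,3R,4R,5S,8S,10R). The C1 side chain, both ring oxygens on C2 and C3, and the ring epoxide all lie on one face.
- C1 reads R in 14 and C3 reads S in 21 only because CIP ranks change.

Assumption: 1, 2, 4, 7, 8, 10, i-Pr2Si(OTf)2, the Tebbe reagent and the D-fructose-derived Shi ketone are taken as commercial.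

Step 1
Reactants: 1 methyl (S)-glycidate; 2 2-methylprop-1-enylmagnesium bromide
Product: 3 methyl (2S)-2-hydroxy-5-methylhex-4-enoate
Conditions: CuBr·SMe2 (15 mol %), THF, −78 to −40 °C; aq NH4Cl
Reagents that add atoms: none
Why: Copper-catalysed SN2 opening of the glycidic ester at its unsubstituted CH2 (organocuprate epoxide opening) outruns attack on the ester at low temperature and leaves the carbinol stereocentre (future C8) untouched.

Step 2
Reactants: 3 methyl (2S)-2-hydroxy-5-methylhex-4-enoate; 4 vinylmagnesium bromide
Product: 6 (4S)-4-hydroxy-7-methylocta-1,6-dien-3-one, via Weinreb amide 5 (not isolated)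
Conditions: MeNH(OMe)·HCl, i-PrMgCl, THF, −20 °C; then 4, −20 to 0 °C; inverse quench into cold 1 M HCl
Reagents that add atoms: N,O-dimethylhydroxylamine hydrochloride, CNOC.Cl (its atoms stand in 5 only)
Why: Magnesium-amide aminolysis followed by the Weinreb ketone synthesis stops at the vinyl ketone through the chelated tetrahedral adduct, the magnesium alkoxide shields C8 from enolisation, and the acidic inverse quench keeps the released amine from adding to the enone.

Step 3
Reactants: 7 2-chloro-N-methoxy-N-methylacetamide; 8 isopropenylmagnesium bromide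
Product: 9 1-chloro-3-methylbut-3-en-2-one
Conditions: THF, −20 to 0 °C; cold 1 M HCl
Reagents that add atoms: none
Why: The Weinreb ketone synthesis gives the α-chloro ketone without over-addition, because the chelated adduct collapses only on quench.

Step 4
Reactants: 9 1-chloro-3-methylbut-3-en-2-one; 10 angelic acid
Product: 11 3-methyl-2-oxobut-3-en-1-yl (Z)-2-methylbut-2-enoate
Conditions: KHCO3, NaI (10 mol %), DMF, rt
Reagents that add atoms: none
Why: SN2 displacement of an α-halo ketone by a carboxylate uses angelic acid as the O-nucleophile, so its acyl group is never activated and the Z double bond cannot drift to the tiglate.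

Step 5
Reactants: 11 3-methyl-2-oxobut-3-en-1-yl (Z)-2-methylbut-2-enoate; 6 (4S)-4-hydroxy-7-methylocta-1,6-dien-3-one
Product: 13 silaketal triene (Z enol ether, 8S), via enoxysilyl triflate 12 (not isolated)
Conditions: i-Pr2Si(OTf)2, Et3N, CH2Cl2, −78 to −20 °C; then 6, Et3N, −78 °C to rt; filtration through Et3N-deactivated silica
Reagents that add atoms: diisopropylsilyl bis(trifluoromethanesulfonate), CC(C)[Si](OS(=O)(=O)C(F)(F)F)(OS(=O)(=O)C(F)(F)F)C(C)C
Why: Soft enolisation at the only enolisable position (C2) should give the (Z)-enoxysilyl triflate, with the acyloxy group trans to the bulkier isopropenyl group, and the remaining Si–OTf bond is then substituted by the secondary alcohol (unsymmetrical silaketal synthesis).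

Step 6
Reactants: 13 silaketal triene
Product: 14 bridged cycloadduct, 3,3-diisopropyl-10-methyl-5-(3-methylbut-2-enyl)-6-oxo-2,4-dioxa-3-silabicyclo[5.3.1]undec-1(10)-en-11-yl angelate, (1R,2R,8S), C1–C7 and C2–O cis
Conditions: PhMe (0.005 M), BHT, base-washed glassware, 110 °C
Reagents that add atoms: none
Why: This is a concerted but asynchronous [4+2] cycloaddition (type 2 intramolecular Diels–Alder reaction, tether on the internal diene carbon C3) of the electron-rich 1-acyloxy-2-silyloxy-3-methyl diene C2=C3–C4=C5 with the vinyl ketone C1=C6, with C5–C6 bonding running ahead of C1–C2 bonding. The closest known reaction type is the silicon-tethered type 2 Diels–Alder reaction that gives bicyclo[n.3.1] bridgehead alkenes, here a bicyclo[5.3.1]undecene whose bridgehead double bond sits trans in a ten-membered ring and is therefore isolable. The cyclohexene ring C1–C6 closes by the suprafacial [4+2] union itself, and the eight-membered ring C1–C7–C8–O–Si–O–C3–C2 closes in the bridged mode when C1–C2 forms, because a five-atom tether can only span the 1,3 positions. C1 and C2 come out cis because the tether forces C7 endo while the (Z)-enol geometry holds the angeloyloxy group in the outside position of C2. The absolute sense comes from C8: the short tether reaches the C3 oxygen without colliding with the C2 ester only when the enone is s-trans and C8 lies above C3, where the C8–H must face the diene and the prenyl group points away, which for (8S) selects the diene face that gives the 1S,2R array of the target. The step needs meta regiochemistry against the para bias of the 2-silyloxy group, secured by the tether length and supported by the 1-acyloxy and 3-methyl groups, and it needs chemoselectivity for the vinyl ketone, secured because the angelate and prenyl alkenes are unactivated and trisubstituted.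

Step 7
Reactants: 14 bridged cycloadduct
Product: 15 6-methylidene bridged diene (C7=C14H2 installed), (1S,2R,8S)
Conditions: Cp2Ti(CH2)(Cl)AlMe2 (Tebbe reagent), pyridine, THF–PhMe, −40 to 0 °C; aq NaOH
Reagents that add atoms: Tebbe reagent, C[Al-]1(C)C[Ti]([Cl+]1)(C1C=CC=C1)C1C=CC=C1
Why: In the Tebbe olefination the non-basic titanium methylidene methylenates the ketone much faster than the hindered conjugated angelate at low temperature, cannot trigger β-elimination of the C2 ester, and leaves the silyl enol ether (the masked C3 ketone) untouched.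

Step 8
Reactants: 15 6-methylidene bridged diene
Product: 17 C8-hydroxy cyclohexenone (C3 ketone, C4=C5, C2 angelate, free C8 hydroxyl), (1S,2R,8S), via acetoxysilyl ether 16 (not isolated)
Conditions: Pd(OAc)2, MeCN, rt to 40 °C; then 48% aq HF, 0 °C
Reagents that add atoms: palladium diacetate, CC(=O)[O-].CC(=O)[O-].[Pd+2] (its acetate stands in 16 only)
Why: In the Saegusa–Ito oxidation divalent palladium attacks the strained bridgehead silyl enol ether, β-hydride elimination of the syn C5 hydrogen gives the endocyclic C4=C5 enone, and fluoride then strips the residual silyl group from the C8 oxygen.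

Step 9
Reactants: 17 C8-hydroxy cyclohexenone; 10 angelic acid
Product: 19 bis-angelate trienone, (1S,2R,8S), via mixed anhydride 18 (not isolated)
Conditions: 10, 2,4,6-Cl3C6H2COCl, Et3N, PhMe, rt, salt filtered off; then 17, PhMe, 80 °C
Reagents that add atoms: 2,4,6-trichlorobenzoyl chloride, O=C(Cl)c1c(Cl)cc(Cl)cc1Cl (its atoms stand in 18 only)
Why: Yamaguchi-type mixed-anhydride esterification without a nucleophilic catalyst is the established way to place an angeloyl group on a hindered secondary alcohol, with retention at C8 and without Z to E isomerisation.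

Step 10
Reactants: 19 bis-angelate trienone
Product: 20 side-chain epoxide dienone, (1S,2R,8S,10R)
Conditions: D-fructose-derived Shi ketone (30 mol %), Oxone, K2CO3, Bu4NHSO4, Na2B4O7–Na2EDTA buffer, MeCN–CH2(OMe)2, 0 °C
Reagents that add atoms: potassium peroxymonosulfate (active part of Oxone), [K+].[O-]S(=O)(=O)OO
Why: In the Shi epoxidation the chiral dioxirane takes the only electron-rich trisubstituted alkene (C10=C11) ahead of the enone, the angelates and the hindered C7=C14 alkene, its spiro transition state should set (10R) under reagent control, and the pseudoequatorial C2–H is poorly aligned for enolisation in the buffer.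

Step 11
Reactants: 20 side-chain epoxide dienone
Product: 21 allylic alcohol, (1S,2R,3S,8S,10R), C3 hydroxyl cis to the C2 angelate
Conditions: NaBH4, CeCl3·7H2O, MeOH, −78 °C
Reagents that add atoms: none
Why: The Luche reduction gives 1,2-reduction only, and hydride should add to the ring face opposite the pseudoaxial C2 angeloyloxy group and the C1 side chain (antiperiplanar to C2–O, Felkin–Anh sense), which places the C3 hydroxyl cis to both.

Step 12
Reactants: 21 allylic alcohol
Product: 22 target CNP0235377.1, (1S,2R,3R,4R,5S,8S,10R)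
Conditions: VO(acac)2 (5 mol %), t-BuOOH, CH2Cl2, 0 °C
Reagents that add atoms: tert-butyl hydroperoxide, CC(C)(C)OO
Why: Vanadium-catalysed hydroxyl-directed epoxidation delivers oxygen to C4=C5 from the face of the C3 hydroxyl (a syn epoxy alcohol, which sets C4 and C5) and ignores the alkenes that lack an allylic hydroxyl group.

Compound list
1 | methyl (S)-glycidate | COC(=O)[C@@H]1CO1 | starting material
2 | 2-methylprop-1-enylmagnesium bromide | CC(C)=C[Mg]Br | starting material
3 | methyl (2S)-2-hydroxy-5-methylhex-4-enoate | COC(=O)[C@H](CC=C(C)C)O | intermediate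
4 | vinylmagnesium bromide | C=C[Mg]Br | starting material
5 | (2S)-2-hydroxy-N-methoxy-N,5-dimethylhex-4-enamide (Weinreb amide) | CON(C)C(=O)[C@H](CC=C(C)C)O | intermediate
6 | (4S)-4-hydroxy-7-methylocta-1,6-dien-3-one | C=CC(=O)[C@H](CC=C(C)C)O | intermediate
7 | 2-chloro-N-methoxy-N-methylacetamide | CON(C)C(=O)CCl | starting material
8 | isopropenylmagnesium bromide | C=C(C)[Mg]Br | starting material
9 | 1-chloro-3-methylbut-3-en-2-one | C=C(C)C(=O)CCl | intermediate
10 | angelic acid, (Z)-2-methylbut-2-enoic acid | C/C=C(/C)C(=O)O | starting material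
11 | 3-methyl-2-oxobut-3-en-1-yl (Z)-2-methylbut-2-enoate | C=C(C)C(=O)COC(=O)/C(C)=C\C | intermediate
12 | (1Z)-2-{[diisopropyl(triflyloxy)silyl]oxy}-3-methylbuta-1,3-dien-1-yl angelate | C=C(C)/C(O[Si](C(C)C)(C(C)C)OS(=O)(=O)C(F)(F)F)=C/OC(=O)/C(C)=C\C | intermediate
13 | silaketal triene, (1Z)-2-({diisopropyl[(4S)-7-methyl-3-oxoocta-1,6-dien-4-yloxy]silyl}oxy)-3-methylbuta-1,3-dien-1-yl angelate | C=CC(=O)[C@H](CC=C(C)C)O[Si](C(C)C)(C(C)C)O/C(C(C)=C)=C\OC(=O)/C(C)=C\C | intermediate
14 | bridged cycloadduct, 6-oxo-2,4-dioxa-3-silabicyclo[5.3.1]undec-1(10)-ene, (1R,2R,8S) | O=C1[C@H](CC=C(C)C)O[Si](C(C)C)(C(C)C)OC2=C(C)CC[C@@H]1[C@H]2OC(=O)/C(C)=C\C | intermediate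
15 | 6-methylidene bridged diene, (1S,2R,8S) | C=C1[C@H](CC=C(C)C)O[Si](C(C)C)(C(C)C)OC2=C(C)CC[C@@H]1[C@H]2OC(=O)/C(C)=C\C | intermediate
16 | C8 acetoxy(diisopropyl)silyl ether of 17 | C=C([C@H](CC=C(C)C)O[Si](C(C)C)(C(C)C)OC(C)=O)[C@@H]1CC=C(C)C(=O)[C@@H]1OC(=O)/C(C)=C\C | intermediate
17 | C8-hydroxy cyclohexenone, (1S,2R,8S) | C=C([C@H](CC=C(C)C)O)[C@@H]1CC=C(C)C(=O)[C@@H]1OC(=O)/C(C)=C\C | intermediate
18 | angelic 2,4,6-trichlorobenzoic mixed anhydride | C/C=C(/C)C(=O)OC(=O)c1c(Cl)cc(Cl)cc1Cl | intermediate
19 | bis-angelate trienone, (1S,2R,8S) | C=C([C@H](CC=C(C)C)OC(=O)/C(C)=C\C)[C@@H]1CC=C(C)C(=O)[C@@H]1OC(=O)/C(C)=C\C | intermediate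
20 | side-chain epoxide dienone, (1S,2R,8S,10R) | C=C([C@H](C[C@H]1OC1(C)C)OC(=O)/C(C)=C\C)[C@@H]1CC=C(C)C(=O)[C@@H]1OC(=O)/C(C)=C\C | intermediate
21 | allylic alcohol, (1S,2R,3S,8S,10R) | C=C([C@H](C[C@H]1OC1(C)C)OC(=O)/C(C)=C\C)[C@@H]1CC=C(C)[C@H](O)[C@@H]1OC(=O)/C(C)=C\C | intermediate
22 | CNP0235377.1, (1S,2R,3R,4R,5S,8S,10R) | C=C([C@H](C[C@H]1OC1(C)C)OC(=O)/C(C)=C\C)[C@@H]1C[C@@H]2O[C@]2(C)[C@H](O)[C@@H]1OC(=O)/C(C)=C\C | target

Total step count: 12. Longest linear sequence: 10 steps (1, 2, 5–12).

Steps most likely to fail

Step 6.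
- What may go wrong: the bridged transition state may be reached too slowly. Silyl transfer, polymerisation of the vinyl ketone, or erosion of facial selectivity through the alternative tether conformation could then take over.
- Fallback: an untethered, intermolecular Diels–Alder union that sets out from 11 and 6.
- TBSOTf/Et3N should turn 11 into the (Z)-tert-butyldimethylsilyl dienol ether F1, and TBSOTf/2,6-lutidine should turn 6 into the O-silylated vinyl ketone F2.
- Heating the two neat or under high pressure should give the cis (endo) ortho cycloadduct F3. Regiochemistry then rests on the 1-acyloxy and 3-methyl groups, and the facial bias on the dipole-minimised conformer of the α'-silyloxy enone. Isomers are removed by chromatography.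
- Tebbe olefination should give the methylenated bis-silyl compound F4, and Pd(OAc)2 the C8 silyl ether enone F5. Aqueous HF comes back to the route at 17.

Step 7.
- What may go wrong: the ketone flanked by the bridgehead and the silyloxy carbon may resist the bulky titanium methylidene, and competing methylenation of the angelate may set in.
- Fallback: a Peterson sequence with a small nucleophile that sets out from 14.
- Me3SiCH2Li/CeCl3 (THF, −78 °C) should add to C7 to give the tertiary β-hydroxysilane F6 (C7 configuration of no consequence).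
- Pd(OAc)2 in MeCN should then give the acetoxysilyl enone β-hydroxysilane F7.
- Aqueous HF should effect the acid Peterson elimination and the Si–O cleavage together, coming back to the route at 17.

Step 8.
- What may go wrong: slow transfer of the hindered enoxysilane to palladium, β-hydride elimination toward the C4 methyl group, or palladium-induced alkene migration.
- Fallback: a selenoxide elimination that sets out from 15.
- PhSeCl (CH2Cl2, −78 °C) should attack the enol ether carbon C4 to give the chlorosilyl α-phenylselanyl ketone F8 (C4 configuration of no consequence).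
- Aqueous HF should free the hydroxy selenide F9, and H2O2/pyridine should give the selenoxide F10. Its syn elimination toward C5 comes back to the route at 17.

Further compounds
F1 | step 6 | (1Z)-2-(tert-butyldimethylsilyloxy)-3-methylbuta-1,3-dien-1-yl angelate | C=C(C)/C(O[Si](C)(C)C(C)(C)C)=C/OC(=O)/C(C)=C\C
F2 | step 6 | (4S)-4-(tert-butyldimethylsilyloxy)-7-methylocta-1,6-dien-3-one | C=CC(=O)[C@H](CC=C(C)C)O[Si](C)(C)C(C)(C)C
F3 | step 6 | cis ortho cycloadduct with C7 ketone, C3 silyl enol ether and C8 silyl ether | O=C([C@H](CC=C(C)C)O[Si](C)(C)C(C)(C)C)[C@@H]1CCC(C)=C(O[Si](C)(C)C(C)(C)C)[C@@H]1OC(=O)/C(C)=C\C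
F4 | step 6 | methylenated bis-silyl compound | C=C([C@H](CC=C(C)C)O[Si](C)(C)C(C)(C)C)[C@@H]1CCC(C)=C(O[Si](C)(C)C(C)(C)C)[C@@H]1OC(=O)/C(C)=C\C
F5 | step 6 | C8 tert-butyldimethylsilyl ether of 17 | C=C([C@H](CC=C(C)C)O[Si](C)(C)C(C)(C)C)[C@@H]1CC=C(C)C(=O)[C@@H]1OC(=O)/C(C)=C\C
F6 | step 7 | bridged tertiary β-hydroxysilane (C7 unassigned) | C[Si](C)(C)CC1(O)[C@H](CC=C(C)C)O[Si](C(C)C)(C(C)C)OC2=C(C)CC[C@@H]1[C@H]2OC(=O)/C(C)=C\C
F7 | step 7 | acetoxysilyl enone β-hydroxysilane (C7 unassigned) | C[Si](C)(C)CC(O)([C@H](CC=C(C)C)O[Si](C(C)C)(C(C)C)OC(C)=O)[C@@H]1CC=C(C)C(=O)[C@@H]1OC(=O)/C(C)=C\C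
F8 | step 8 | chlorosilyl α-phenylselanyl ketone (C4 unassigned) | C=C([C@H](CC=C(C)C)O[Si](Cl)(C(C)C)C(C)C)[C@@H]1CCC(C)([Se]c2ccccc2)C(=O)[C@@H]1OC(=O)/C(C)=C\C
F9 | step 8 | hydroxy selenide (C4 unassigned) | C=C([C@H](CC=C(C)C)O)[C@@H]1CCC(C)([Se]c2ccccc2)C(=O)[C@@H]1OC(=O)/C(C)=C\C
F10 | step 8 | selenoxide (C4 and Se unassigned) | C=C([C@H](CC=C(C)C)O)[C@@H]1CCC(C)([Se](=O)c2ccccc2)C(=O)[C@@H]1OC(=O)/C(C)=C\C
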